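**Remark on conventions (one line):** atoms are numbered as in germacranolides (ring C1–C10, lactone carbons C11–C13, ester carbon C14, methyl C15); α/β refer to the usual drawing with H‑7 α. Compounds 11, 12, 14 and 15 are carried as C11 epimers, a centre that becomes planar again in 16.

## The problem

Target 28 is a ten‑membered carbocycle (C1–C10) trans‑fused at C6/C7 to an α‑methylene‑γ‑lactone. It carries the dienoate C10(CO2Me)=C1–C2=C3 with both ring double bonds cis, directly attached to the trans (4α,5β) epoxide. Six contiguous stereocentres (4R,5R,6S,7R,8S,9S) sit on this mobile ring and two more (2R,3S) in the cis‑dimethyl epoxy ester on O8. C7 is the only ring CH without oxygen, so it must relay to C6 (O trans), C8 (O cis to C11) and, through them, to C5 and C9 (8,9‑threo). The vinyl epoxide, the methylene lactone, the alkylidene ester with its allylic acetate and the vicinal diester tolerate neither acid, strong base, soft nucleophiles nor heat, and O8 and O9 carry different acyl groups. Closing a ten‑membered ring that holds a cis,cis‑diene and an epoxide from an open chain is the classical weak point.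

The feature that removes it is this: the ring atoms C4–C9 with C15 and C11–C13 are exactly the carbon skeleton of carvone (ring B), C9 being its carbonyl carbon and C4 its methyl‑bearing α‑carbon. The remaining C10(C14)=C1–C2=C3 is a four‑carbon dienoate inserted into the C9–C4 bond. A cis‑fused bicyclo[4.4.0] system (ring A = C9, C10, C1, C2, C3, C4; ring B = C4–C9) with oxygen on C9 and a nucleofuge on C5 is therefore set up to fragment to the macrocycle with all three ring alkene geometries predetermined.

## Retrosynthesis

**28 ⇒ 22 + 26 ⇒ 18.** The acyl C–O bond at O8 is cut first (22 and acid 26), then the acetate at O9 (20), the C9–H bond (ketone 19) and the two epoxide C–O bonds (trienone 18). This order keeps the acid‑labile vinyl epoxide and both esters out of the skeleton‑forming chemistry. O8 and O9 are differentiated for free because C9 emerges as a ketone while O8 is silylated. The forward steps must epoxidise only the C4=C5 bond from its outer face and reduce the C9 ketone 1,2 with Felkin–Anh control by the C8 silyloxy group.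

**18 ⇒ 16 (key).** The C4–C9 bond is re‑formed, which turns the macrocycle into the cis‑fused hexalin 16 with a silyloxy group on C9 and a sulfonyl group on C5. This is preferred over cutting C6–C7, C1–C2 or C2=C3, which are all open‑chain macrocyclisations that need every stereocentre in place on a floppy chain. In 16 the cis geometry of C10=C1 and C2=C3 is a consequence of the six‑membered ring A, and the trans C4=C5 bond a consequence of a chair. The forward reaction is an alkoxide‑triggered Grob fragmentation.

**16 ⇒ 12 + 13.** Ring A is cut at C3–C4 and C9–C10. Pyrone 13 supplies C10, C14, C1, C2 and C3 in one inverse‑demand [4+2]/CO2‑extrusion with silyl enol ether 12. Stepwise annulations would need several steps and give the same adduct. Aromatisation is impossible because both new sp3 carbons are quaternary. The forward step must place the silyloxy carbon next to the ester carbon (normal pyrone regiochemistry) and add to the α face of ring B.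

**12 ⇒ 11 ⇒ 10 ⇒ 8.** The C5–S bond (and the masking C13–S bond) come from reversible sulfinate addition to enone lactone 10, which puts the nucleofuge equatorial. The enol ether follows by regioselective soft enolisation. The C8–O bond comes from enolate hydroxylation of 8, whose trans‑lactone locks ring B so that axial attack gives the 8β oxygen.

**8 ⇒ 7 ⇒ 5 ⇒ 4 ⇒ 1.** The lactone C–O bond is cut to hydroxy acid 7. The C6–O bond is traced to singlet‑oxygen addition to dienol ether 5, anti to the side chain. The C12 oxidation level comes from acid 4, made from (S)‑carvone 1 by allylic chlorination and oxidation. Carvone provides ten of the fifteen skeletal carbons and the C7 configuration from which all others are relayed.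

**26 ⇒ 25 ⇒ 24 ⇒ 23.** The cis‑dimethyl epoxy acid comes from Sharpless epoxidation of tiglyl alcohol 24 (from tiglic acid 23) and oxidation.

## Roads not taken

**Alternative 1:** (the most obvious) cut C6–C7 and the lactone C–O bond. The forward step is an intramolecular Barbier/Nozaki–Hiyama–Kishi allylation of epoxy aldehyde/allylic bromide A1 (CrCl2 or indium), which would close the ring and form C6, C7 and the lactone at once. The chosen plan is better for three reasons. A1 must be assembled as an open chain that already holds C4, C5, C8, C9, a (Z,Z)‑dienoate with an allylic acetate and a cis‑vinyl epoxide next to an enolisable epoxy aldehyde. The low‑valent metal can ionise the allylic acetate or open the vinyl epoxide. Ring closure and C6/C7 selectivity depend on a ten‑membered transition state with only remote control. In the chosen route the ring is opened from a bicycle, not closed, and the alkene geometries are fixed by rings.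

**Alternative 2:** cut C5–C10. The forward step is a photochemical conrotatory 6π ring opening of the cis‑fused eudesma‑1,3‑diene A2 (angular ester on C10) to the 1(10),2,4‑triene A3, followed by 4,5‑epoxidation. A3 is a conjugated trienoate that absorbs at longer wavelength than A2, so it is consumed under the conditions that form it and only a photostationary mixture results. The two conrotatory senses give different C10=C1/C4=C5 geometries with nothing but sterics to choose between them. A2 needs a decalin with a quaternary ester‑bearing carbon and five further stereocentres, two of which are built only to be destroyed. The chosen fragmentation is thermal, irreversible and geometry‑defined.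

**Alternative 3:** cut C6–C7 by a [3,3] shift. The forward step is an anionic oxy‑Cope rearrangement of dialkenyl cyclohexadienol A4, made from a dearomatised salicylate ester that would supply C9, C10 and C1–C4 with the cis,cis‑diene already present. The C9 alkoxide of A4 is a vinylogous aldolate of the dienoate. Heterolysis of C4–C9 to a β‑keto‑ester trienolate should outrun the concerted shift, giving an open polyene that recloses through C2 to a six‑membered ring. C6/C7 would depend on an enol ether geometry and on a quaternary centre for which no reliable enantioselective dearomative alkenylation exists, and C5 and C8 would still lack oxygen. The chosen plan uses the same facile heterolysis productively, because in 16 the two ends are tied together by ring B.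

Key step: step 11

## Route

Step 1
Reactants: 1 (S)-(+)-carvone
Product: 2 (5S)-5-(3-chloroprop-1-en-2-yl)-2-methylcyclohex-2-en-1-one
Conditions: Ca(OCl)2, solid CO2, CH2Cl2/H2O, 0 °C
Reagents that add atoms: calcium hypochlorite, [Ca+2].[O-]Cl.[O-]Cl
Why: Ene-type allylic chlorination: HOCl attacks the electron-rich 1,1-disubstituted alkene and the double bond shifts to the 2-(chloromethyl)allyl unit; the electron-poor enone alkene does not react and C7 is untouched.

Step 2
Reactants: 2 (5S)-5-(3-chloroprop-1-en-2-yl)-2-methylcyclohex-2-en-1-one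
Product: 3 2-[(1S)-4-methyl-5-oxocyclohex-3-en-1-yl]prop-2-enal
Conditions: N-methylmorpholine N-oxide, KI (cat.), MeCN, 50 °C
Reagents that add atoms: N-methylmorpholine N-oxide, C[N+]1([O-])CCOCC1
Why: Kornblum-type oxidation: SN2 O-alkylation of the amine N-oxide by the primary allylic chloride and collapse of the alkoxyammonium ion give the 2-substituted acrolein without touching the enone.

Step 3
Reactants: 3 2-[(1S)-4-methyl-5-oxocyclohex-3-en-1-yl]prop-2-enal
Product: 4 2-[(1S)-4-methyl-5-oxocyclohex-3-en-1-yl]prop-2-enoic acid
Conditions: NaClO2, NaH2PO4, 2-methylbut-2-ene, t-BuOH/H2O, 0 °C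
Reagents that add atoms: sodium chlorite, [Na+].[O-]Cl=O
Why: Pinnick oxidation; chlorite oxidises only the aldehyde and the alkene scavenger traps HOCl, so both alkenes survive.

Step 4
Reactants: 4 2-[(1S)-4-methyl-5-oxocyclohex-3-en-1-yl]prop-2-enoic acid
Product: 5 trimethylsilyl 2-[(1R)-4-methyl-5-(trimethylsilyloxy)cyclohexa-2,4-dien-1-yl]prop-2-enoate
Conditions: Me3SiCl, NaI, Et3N, MeCN, 25 °C
Reagents that add atoms: chlorotrimethylsilane, C[Si](C)(C)Cl
Why: Thermodynamic silylation (Me3SiI formed in situ, amine base) gives the more substituted, through-conjugated 1-siloxy-1,3-diene by loss of a C6 proton and silylates the acid; no free enolate is present, so the acrylate is not attacked and C7 keeps its configuration.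

Step 5
Reactants: 5 trimethylsilyl 2-[(1R)-4-methyl-5-(trimethylsilyloxy)cyclohexa-2,4-dien-1-yl]prop-2-enoate
Product: 7 2-[(1S,2R)-2-hydroxy-4-methyl-5-oxocyclohex-3-en-1-yl]prop-2-enoic acid, via endoperoxide 6 (not isolated)
Conditions: O2, tetraphenylporphyrin (cat.), visible light, CH2Cl2, −78 °C; PPh3; then citric acid, MeOH/H2O, 0 °C
Reagents that add atoms: dioxygen, O=O
Why: [4+2] addition of singlet oxygen across C9/C6 of the siloxydiene from the face opposite the C7 side chain, collapse of the endoperoxide by silyl transfer to the γ-silylperoxy enone, phosphine reduction of the O–O bond and mild desilylation; this sets C6 with oxygen trans to the C7 substituent.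

Step 6
Reactants: 7 2-[(1S,2R)-2-hydroxy-4-methyl-5-oxocyclohex-3-en-1-yl]prop-2-enoic acid
Product: 8 (3aS,7aR)-6-methyl-3-methylidene-3,3a,4,7a-tetrahydro-1-benzofuran-2,5-dione
Conditions: EDC·HCl, DMAP (cat.), CH2Cl2, 0 to 25 °C
Reagents that add atoms: none
Why: Steglich-type carbodiimide lactonisation of the trans-diequatorial hydroxy acid gives the trans-fused γ-lactone, which locks ring B in one chair for the following steps.

Step 7
Reactants: 8 (3aS,7aR)-6-methyl-3-methylidene-3,3a,4,7a-tetrahydro-1-benzofuran-2,5-dione
Product: 10 (3aS,4S,7aR)-4-[tert-butyl(dimethyl)silyl]oxy-6-methyl-3-methylidene-3,3a,4,7a-tetrahydro-1-benzofuran-2,5-dione (8β-silyloxy), via sodium alkoxide 9 (not isolated)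
Conditions: NaN(SiMe3)2, THF, −78 °C; 2-(phenylsulfonyl)-3-phenyloxaziridine; then t-BuMe2SiOTf, −78 to 0 °C
Reagents that add atoms: 2-(phenylsulfonyl)-3-phenyloxaziridine, O=S(=O)(c1ccccc1)N1OC1c1ccccc1; tert-butyldimethylsilyl triflate, CC(C)(C)[Si](C)(C)OS(=O)(=O)C(F)(F)F
Why: Kinetic α′-deprotonation at C8 and electrophilic hydroxylation of the enolate; on the lactone-locked ring the oxidant should attack axially, anti to the pseudoaxial C7–H, giving the 8β oxygen (cis to C7–C11), and the alkoxide is silylated in the same flask.

Step 8
Reactants: 10 8β-silyloxy enone lactone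
Product: 11 bis(phenylsulfonyl) ketone (4α-Me; 5β-SO2Ph; 13-SO2Ph; C11 epimers)
Conditions: PhSO2Na, AcOH, DMF, 40 °C
Reagents that add atoms: sodium benzenesulfinate, [Na+].[O-]S(=O)c1ccccc1
Why: Reversible sulfa-Michael addition to both acceptors; thermodynamic control places the large phenylsulfonyl group equatorial at C5 (trans to C6–O) and the C4 methyl equatorial, and the exo-methylene lactone is masked as its β-sulfonyl adduct.

Step 9
Reactants: 11 bis(phenylsulfonyl) ketone
Product: 12 C9 trimethylsilyl enol ether of 11 (C9=C4 double bond)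
Conditions: Me3SiOTf, Et3N, CH2Cl2, −78 to 0 °C
Reagents that add atoms: trimethylsilyl triflate, C[Si](C)(C)OS(=O)(=O)C(F)(F)F
Why: Soft enolisation: the axial C4–H is removed in preference to the equatorial C8–H, giving the tetrasubstituted enol ether without a free enolate, so sulfinate is not expelled.

Step 10
Reactants: 12 C9 trimethylsilyl enol ether; 13 methyl 2-oxo-2H-pyran-3-carboxylate
Product: 16 cis-fused hexalin (ring A C9(OSiMe3)–C10(CO2Me)=C1–C2=C3–C4(Me); 5β-SO2Ph; 8β-OSi; methylene lactone restored), via cycloadduct 14 (not isolated), via masked hexalin 15 (not isolated)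
Conditions: toluene, 100 °C, sealed tube; then DBU, 25 °C
Reagents that add atoms: none
Why: Inverse-electron-demand Diels–Alder reaction of the electron-poor 2-pyrone with the silyl enol ether (nucleophilic C4 bonds to pyrone C6, C9 to the ester-bearing C3), then retro-[4+2] loss of CO2; the diene cannot aromatise because both new sp3 carbons are quaternary. The pyrone adds to the α face, opposite the axial 8β-silyloxy group, so C3 becomes equatorial on ring B and the C4 methyl and C9 oxygen β; DBU then regenerates the methylene lactone by E1cB loss of sulfinate.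

Step 11
Reactants: 16 cis-fused hexalin
Product: 18 trienone (8β-silyloxy-9-oxogermacra-1(10),2,4,11(13)-tetraen-12,6α-olid-14-oic acid methyl ester; ring bonds cis at C10=C1 and C2=C3; trans at C4=C5), via alkoxide 17 (not isolated)
Conditions: Bu4NF (1.1 equiv), THF, −78 °C; pH 7 buffer
Reagents that add atoms: none
Why: Proposed new method: fluoride cleaves the tertiary Me3Si–O bond (the secondary t-BuMe2Si ether is far slower) to give alkoxide 17, whose O–C9–C4–C5–S array is that of a Grob fragmentation: the oxygen lone pair forms the C9 ketone, the C4–C9 bond breaks with its electrons stabilised through C3=C2–C1=C10 by the ester (a bis-vinylogous retro-aldol), and the anti-periplanar equatorial sulfinate leaves to form C4=C5. The closest known reaction type is the Wharton–Grob fragmentation of decalin 1,3-diol monosulfonates to cyclodecenones, combined with E1cB loss of sulfinate from a stabilised carbanion. No ring is closed; the ten-membered ring arises by cleavage of the bond shared by rings A and B. No sp3 stereocentre is formed: C10=C1 and C2=C3 keep the cis ring geometry they had in ring A, and C4=C5 is formed trans in the ring because C3 is equatorial on ring B (anti to C6) and the C5–S bond is anti-periplanar to C4–C9. The step needs fragmentation to outrun silyl migration from O8, retro-aldol cleavage without elimination and conjugate re-addition of sulfinate; the aligned nucleofuge, the low temperature and the buffered quench are meant to secure this. The conformer that is formed has H-5 anti to H-6 and exposes the α face at C4 and the β face at C5, which step 12 uses.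

Step 12
Reactants: 18 trienone
Product: 19 4α,5β-epoxy ketone
Conditions: dimethyldioxirane, acetone/CH2Cl2, −40 to 0 °C
Reagents that add atoms: dimethyldioxirane, CC1(C)OO1
Why: Electrophilic epoxidation of the only electron-rich alkene (the trisubstituted C4=C5 is twisted out of conjugation, the others are acceptor-substituted); attack on the outer face of the trans ring alkene, as in other 6α,12-olide germacradienes, should give the 4α,5β-epoxide, whose C5–O bond takes the place of the former C5–S bond.

Step 13
Reactants: 19 4α,5β-epoxy ketone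
Product: 20 9α-alcohol
Conditions: NaBH4, CeCl3·7H2O, MeOH/THF, −78 °C
Reagents that add atoms: none
Why: Luche reduction: hard 1,2-hydride delivery to the cross-conjugated ketone; Felkin–Anh attack anti to the bulky, non-chelating α-silyloxy group should give the 8,9-threo (9α) alcohol.

Step 14
Reactants: 20 9α-alcohol
Product: 21 9α-acetate
Conditions: Ac2O, pyridine, DMAP (cat.), CH2Cl2, 0 °C
Reagents that add atoms: acetic anhydride, CC(=O)OC(C)=O
Why: Standard acylation of the allylic secondary alcohol under conditions too mild for epoxide opening.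

Step 15
Reactants: 21 9α-acetate
Product: 22 8β-alcohol (9α-acetoxy-4α,5β-epoxy-8β-hydroxy lactone ester)
Conditions: Bu4NF, AcOH, THF, 0 °C
Reagents that add atoms: none
Why: Buffered fluoride desilylation; acetic acid suppresses 1,2-acetyl migration and epoxide opening.

Step 16
Reactants: 23 tiglic acid
Product: 24 (E)-2-methylbut-2-en-1-ol
Conditions: LiAlH4, Et2O, 0 °C
Reagents that add atoms: none
Why: Hydride reduction of the acid to the allylic alcohol with retention of the E geometry.

Step 17
Reactants: 24 (E)-2-methylbut-2-en-1-ol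
Product: 25 [(2S,3S)-2,3-dimethyloxiran-2-yl]methanol
Conditions: Ti(OiPr)4 (cat.), L-(+)-diethyl tartrate (cat.), t-BuOOH, 4 Å molecular sieves, CH2Cl2, −20 °C
Reagents that add atoms: tert-butyl hydroperoxide, CC(C)(C)OO
Why: Sharpless asymmetric epoxidation; the L-(+)-tartrate catalyst delivers oxygen to the face that gives the (2S,3S) epoxy alcohol, and the E alkene fixes the cis relation of the two methyl groups.

Step 18
Reactants: 25 [(2S,3S)-2,3-dimethyloxiran-2-yl]methanol
Product: 26 (2R,3S)-2,3-dimethyloxirane-2-carboxylic acid
Conditions: RuCl3 (cat.), NaIO4, MeCN/EtOAc/H2O, 0 to 25 °C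
Reagents that add atoms: sodium periodate, [Na+].[O-]I(=O)(=O)=O; water, O
Why: RuO4-type oxidation of the primary alcohol to the acid; the quaternary α-carbon cannot epimerise, and the descriptor at C2 changes to R only through the priority change.

Step 19
Reactants: 22 8β-alcohol; 26 (2R,3S)-2,3-dimethyloxirane-2-carboxylic acid
Product: 28 target CNP0229507.5, via mixed anhydride 27 (not isolated)
Conditions: 2,4,6-trichlorobenzoyl chloride, Et3N, THF, 25 °C; then 22, DMAP, toluene, 25 °C
Reagents that add atoms: none
Why: Yamaguchi esterification through the mixed anhydride and the acylpyridinium ion; acylation at O8 with retention completes the target under conditions too mild to open either epoxide.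

## Compound list

1 | (S)-(+)-carvone | CC1=CC[C@@H](CC1=O)C(C)=C | starting material
2 | (5S)-5-(3-chloroprop-1-en-2-yl)-2-methylcyclohex-2-en-1-one | CC1=CC[C@@H](CC1=O)C(=C)CCl | intermediate
3 | 2-[(1S)-4-methyl-5-oxocyclohex-3-en-1-yl]prop-2-enal | CC1=CC[C@@H](CC1=O)C(=C)C=O | intermediate
4 | 2-[(1S)-4-methyl-5-oxocyclohex-3-en-1-yl]prop-2-enoic acid | CC1=CC[C@@H](CC1=O)C(=C)C(=O)O | intermediate
5 | trimethylsilyl 2-[(1R)-4-methyl-5-(trimethylsilyloxy)cyclohexa-2,4-dien-1-yl]prop-2-enoate | CC1=C(O[Si](C)(C)C)C[C@@H](C(=C)C(=O)O[Si](C)(C)C)C=C1 | intermediate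
6 | endoperoxide: trimethylsilyl 2-[5-methyl-4-(trimethylsilyloxy)-2,3-dioxabicyclo[2.2.2]oct-5-en-7-yl]prop-2-enoate, peroxide bridge anti to the side chain | CC1=C[C@H]2OO[C@]1(O[Si](C)(C)C)C[C@H]2C(=C)C(=O)O[Si](C)(C)C | intermediate (not isolated)
7 | 2-[(1S,2R)-2-hydroxy-4-methyl-5-oxocyclohex-3-en-1-yl]prop-2-enoic acid | CC1=C[C@@H](O)[C@@H](CC1=O)C(=C)C(=O)O | intermediate
8 | (3aS,7aR)-6-methyl-3-methylidene-3,3a,4,7a-tetrahydro-1-benzofuran-2,5-dione | CC1=C[C@H]2OC(=O)C(=C)[C@@H]2CC1=O | intermediate
9 | sodium alkoxide of the 8β-hydroxy derivative of 8 (O at C8 cis to C7–C11) | CC1=C[C@H]2OC(=O)C(=C)[C@@H]2[C@H]([O-])C1=O.[Na+] | intermediate (not isolated)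
10 | (3aS,4S,7aR)-4-[tert-butyl(dimethyl)silyl]oxy-6-methyl-3-methylidene-3,3a,4,7a-tetrahydro-1-benzofuran-2,5-dione | CC1=C[C@H]2OC(=O)C(=C)[C@@H]2[C@H](O[Si](C)(C)C(C)(C)C)C1=O | intermediate
11 | bis(phenylsulfonyl) ketone: 10 with H/PhSO2 added across C4=C5 (4α-Me, 5β-SO2Ph) and across C11=C13 (13-SO2Ph, C11 epimers) | C[C@@H]1C(=O)[C@@H](O[Si](C)(C)C(C)(C)C)[C@H]2C(CS(=O)(=O)c3ccccc3)C(=O)O[C@@H]2[C@H]1S(=O)(=O)c1ccccc1 | intermediate
12 | C9 trimethylsilyl enol ether of 11 (C9=C4) | CC1=C(O[Si](C)(C)C)[C@@H](O[Si](C)(C)C(C)(C)C)[C@H]2C(CS(=O)(=O)c3ccccc3)C(=O)O[C@@H]2[C@H]1S(=O)(=O)c1ccccc1 | intermediate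
13 | methyl 2-oxo-2H-pyran-3-carboxylate | COC(=O)C1=CC=COC1=O | starting material
14 | [4+2] adduct: 2-oxabicyclo[2.2.2]oct-5-en-3-one spanning C4 and C9 on the α face (endo/exo mixture at the two pyrone-derived bridgeheads) | C[C@]12[C@H](S(=O)(=O)c3ccccc3)[C@H]3OC(=O)C(CS(=O)(=O)c4ccccc4)[C@@H]3[C@H](O[Si](C)(C)C(C)(C)C)[C@@]1(O[Si](C)(C)C)C1(C(=O)OC)C=CC2OC1=O | intermediate (not isolated)
15 | cis-fused hexalin with masked lactone (4β-Me, 9β-OSiMe3, 5β-SO2Ph, 8β-OSi, 13-SO2Ph, C11 epimers) | C[C@@]12C=CC=C(C(=O)OC)[C@]1(O[Si](C)(C)C)[C@@H](O[Si](C)(C)C(C)(C)C)[C@H]3C(CS(=O)(=O)c4ccccc4)C(=O)O[C@@H]3[C@H]2S(=O)(=O)c1ccccc1 | intermediate (not isolated)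
16 | cis-fused hexalin with 11(13)-methylene lactone (4β-Me, 9β-OSiMe3, 5β-SO2Ph, 8β-OSi) | C[C@@]12C=CC=C(C(=O)OC)[C@]1(O[Si](C)(C)C)[C@@H](O[Si](C)(C)C(C)(C)C)[C@H]3C(=C)C(=O)O[C@@H]3[C@H]2S(=O)(=O)c1ccccc1 | intermediate
17 | tetrabutylammonium C9-alkoxide of 16 | C[C@@]12C=CC=C(C(=O)OC)[C@]1([O-])[C@@H](O[Si](C)(C)C(C)(C)C)[C@H]3C(=C)C(=O)O[C@@H]3[C@H]2S(=O)(=O)c1ccccc1.CCCC[N+](CCCC)(CCCC)CCCC | intermediate (not isolated)
18 | trienone: methyl 8β-[tert-butyl(dimethyl)silyl]oxy-9-oxogermacra-1(10),2,4,11(13)-tetraen-12,6α-olid-14-oate (ring bonds cis, cis, trans) | O=C1/C(C(=O)OC)=C\C=C/C(C)=C/[C@H]2OC(=O)C(=C)[C@@H]2[C@@H]1O[Si](C)(C)C(C)(C)C | intermediate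
19 | 4α,5β-epoxide of 18 | O=C1/C(C(=O)OC)=C\C=C/[C@@]2(C)O[C@@H]2[C@H]3OC(=O)C(=C)[C@@H]3[C@@H]1O[Si](C)(C)C(C)(C)C | intermediate
20 | 9α-alcohol | O[C@H]1/C(C(=O)OC)=C\C=C/[C@@]2(C)O[C@@H]2[C@H]3OC(=O)C(=C)[C@@H]3[C@@H]1O[Si](C)(C)C(C)(C)C | intermediate
21 | 9α-acetate | CC(=O)O[C@H]1/C(C(=O)OC)=C\C=C/[C@@]2(C)O[C@@H]2[C@H]3OC(=O)C(=C)[C@@H]3[C@@H]1O[Si](C)(C)C(C)(C)C | intermediate
22 | 8β-alcohol (9α-acetoxy-4α,5β-epoxy-8β-hydroxy lactone ester) | CC(=O)O[C@H]1/C(C(=O)OC)=C\C=C/[C@@]2(C)O[C@@H]2[C@H]3OC(=O)C(=C)[C@@H]3[C@@H]1O | intermediate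
23 | tiglic acid, (E)-2-methylbut-2-enoic acid | C/C=C(\C)C(=O)O | starting material
24 | (E)-2-methylbut-2-en-1-ol | C/C=C(\C)CO | intermediate
25 | [(2S,3S)-2,3-dimethyloxiran-2-yl]methanol | OC[C@]1(C)O[C@H]1C | intermediate
26 | (2R,3S)-2,3-dimethyloxirane-2-carboxylic acid | OC(=O)[C@]1(C)O[C@H]1C | intermediate
27 | (2R,3S)-2,3-dimethyloxirane-2-carboxylic 2,4,6-trichlorobenzoic anhydride | O=C(OC(=O)c1c(Cl)cc(Cl)cc1Cl)[C@]1(C)O[C@H]1C | intermediate (not isolated)
28 | CNP0229507.5 | C=C1C(=O)O[C@H]2[C@H]1[C@H](OC(=O)[C@]1(C)O[C@H]1C)[C@@H](OC(C)=O)/C(C(=O)OC)=C\C=C/[C@@]1(C)O[C@H]21 | target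

## Step count and least certain steps

Total step count: 19. Longest linear sequence: 16 steps (steps 1–15 and 19); steps 16–18 prepare acid 26.

**Step 11 (key step, Proposed new method).** After Si–O cleavage the alkoxide may undergo only the retro-aldol-type C4–C9 cleavage without expelling sulfinate, or silyl migration from O8 may compete. The product may also be lost by thermal 6π ring closure or by conjugate re-addition of sulfinate during work-up, because it is a strained, doubly activated triene. The fallback uses known reaction types and changes the mechanism from ionic to radical. It sets out from 16: methanolysis of the tertiary silyl ether (citric acid, MeOH) gives the tertiary alcohol F1. Alkoxy-radical β-fragmentation (PhI(OAc)2, I2, visible light) then cleaves the C4–C9 bond to the C9 ketone and a tertiary allylic C4 radical, which expels a phenylsulfonyl radical. The route is rejoined at 18.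

**Step 10.** The cycloaddition may be slow or add to the wrong face, because two adjacent quaternary carbons are formed on a tetrasubstituted enol ether; wrong-face addition would later give the cis C4=C5 bond, and loss of the silyl group may compete. The fallback is a stepwise annulation from 12. A Me3SiOTf-catalysed Mukaiyama–Michael addition to C6 of 13 forms the C3–C4 bond first and gives the keto dihydropyranone F2 (C4 is now quaternary, so base can be used). Et3N-promoted intramolecular aldol addition of the malonate-type carbon to the C9 ketone, loss of CO2 on warming and DBU treatment give the alcohol F1. Silylation with N-(trimethylsilyl)imidazole returns to 16.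

**Step 7.** Enolate oxidation may show poor facial selectivity, since steric approach anti to the neighbouring C7 substituent could override axial attack and give the 8α oxygen, which would also misdirect step 10. The fallback sets out from 8: the same hydroxylation without silylation gives the 8α-alcohol F3. Mitsunobu inversion (4-nitrobenzoic acid, PPh3, diisopropyl azodicarboxylate) gives the 8β-ester F4, brief methanolysis (K2CO3, MeOH, −20 °C) the 8β-alcohol F5, and silylation (t-BuMe2SiOTf, 2,6-lutidine) returns to 10.

**Step 5 (with step 4).** Step 4 may form the cross-conjugated dienol ether by α′-deprotonation, which would put oxygen on the wrong carbon, and singlet oxygen may react with poor face selectivity. The fallback sets out from 4: deconjugation (LiN(iPr)2, 2.2 equiv, THF, −78 °C, then kinetic protonation with AcOH) gives the β,γ-unsaturated keto acid F6. Epoxidation of C5=C6 anti to the side chain (m-CPBA) gives the epoxide F7, and Et3N-induced E1cB opening returns to 7.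

**Step 13.** Hydride may add from the wrong face, or the alkylidene keto ester may be reduced in a conjugate sense, because the ring conformation and not the acyclic model may control the approach. The fallback sets out from 19: if the 9β-alcohol F8 is formed, Mitsunobu esterification with acetic acid (PPh3, diisopropyl azodicarboxylate) inverts C9 and returns directly to 21.

## Further compounds

F1 | step 11 | C9 tertiary alcohol corresponding to 16 | C[C@@]12C=CC=C(C(=O)OC)[C@]1(O)[C@@H](O[Si](C)(C)C(C)(C)C)[C@H]3C(=C)C(=O)O[C@@H]3[C@H]2S(=O)(=O)c1ccccc1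
F2 | step 10 | keto dihydropyranone from Michael addition of 12 to C6 of 13 (C4 quaternary, pyranone on the α face, pyranone centres unassigned, C11 epimers) | C[C@@]1(C4C=CC(C(=O)OC)C(=O)O4)C(=O)[C@@H](O[Si](C)(C)C(C)(C)C)[C@H]2C(CS(=O)(=O)c3ccccc3)C(=O)O[C@@H]2[C@H]1S(=O)(=O)c1ccccc1
F3 | step 7 | 8α-hydroxy derivative of 8 | CC1=C[C@H]2OC(=O)C(=C)[C@@H]2[C@@H](O)C1=O
F4 | step 7 | 8β-(4-nitrobenzoyloxy) derivative of 8 | CC1=C[C@H]2OC(=O)C(=C)[C@@H]2[C@H](OC(=O)c3ccc(cc3)[N+](=O)[O-])C1=O
F5 | step 7 | 8β-hydroxy derivative of 8 | CC1=C[C@H]2OC(=O)C(=C)[C@@H]2[C@H](O)C1=O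
F6 | step 5 | 2-[4-methyl-5-oxocyclohex-2-en-1-yl]prop-2-enoic acid (C7 as in 4, C4 epimers) | CC1C=C[C@@H](CC1=O)C(=C)C(=O)O
F7 | step 5 | C5–C6 α-epoxide of F6 (anti to the side chain) | CC1[C@H]2O[C@H]2[C@@H](CC1=O)C(=C)C(=O)O
F8 | step 13 | 9β-alcohol (C9 epimer of 20) | O[C@@H]1/C(C(=O)OC)=C\C=C/[C@@]2(C)O[C@@H]2[C@H]3OC(=O)C(=C)[C@@H]3[C@@H]1O[Si](C)(C)C(C)(C)C
A1 | alternative 1 | seco C6–C7 epoxy aldehyde with (Z)-2-(bromomethyl)enoate terminus | BrC/C(C(=O)OC)=C\[C@H](OC(=O)[C@]1(C)O[C@H]1C)[C@@H](OC(C)=O)/C(C(=O)OC)=C\C=C/[C@@]1(C)O[C@@H]1C=O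
A2 | alternative 2 | cis-fused eudesma-1,3-diene with C10 ester (5β-H, 10β-CO2Me, 8β-OSi, 9α-OAc, 6α,12-lactone) | C=C1C(=O)O[C@H]2[C@H]1[C@H](O[Si](C)(C)C(C)(C)C)[C@@H](OC(C)=O)[C@@]1(C(=O)OC)C=CC=C(C)[C@@H]21
A3 | alternative 2 | ring-opened 1(10),2,4-triene from A2 | CC(=O)O[C@H]1/C(C(=O)OC)=C\C=C/C(C)=C/[C@H]2OC(=O)C(=C)[C@@H]2[C@@H]1O[Si](C)(C)C(C)(C)C
A4 | alternative 3 | trans-5,6-dialkenyl cyclohexadienol for anionic oxy-Cope rearrangement (one enantiomer drawn) | COC(=O)C1=CC=C[C@@](C)(/C=C/O[Si](C)(C)C(C)(C)C)[C@]1(O)/C=C/C(=C)C(=O)OC
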